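The sphingoid chain is cut between its two secondary carbinol carbons, C3 and C4. C4 is an O-bearing CH flanked by the C5 methylene, so the whole C4–C17 tail (C6=C7 E-alkene and trans-cyclopropane ring in place as passengers) is carried as a primary O-alkyl diisopropylcarbamate. (−)-Sparteine/s-BuLi removes its pro-S hydrogen, and the configurationally stable α-oxy organolithium adds to the formyl carbon (future C3) of L-serine-derived Garner aldehyde. One operation thus joins the fragments, forms C3–C4 and sets both carbinol centres next to the C2 nitrogen centre. Acidolysis, carbamate removal and N-acylation with (R)-2-hydroxypentacosanoic acid finish the ceramide.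

Key step: step 7

Remark: locants C1–C17 are those of the sphingoid chain (C2 bears nitrogen; the three-membered ring spans C12 and C13). The Charette ligand, (−)-sparteine, Garner's aldehyde and methyl (R)-glycidate are taken as purchased.

Step 1
Reactants: 1 (2E)-hept-2-en-1-ol
Product: 2 [(1S,2S)-2-butylcyclopropyl]methanol
Conditions: Et2Zn, CH2I2, DME, (4R,5R)-2-butyl-N,N,N',N'-tetramethyl-1,3,2-dioxaborolane-4,5-dicarboxamide (1.2 equiv), CH2Cl2, −10 °C to rt; aq. NH4Cl
Reagents that add atoms: diiodomethane, ICI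
Why: Charette's dioxaborolane-directed asymmetric Simmons–Smith cyclopropanation, in which the zinc alkoxide of 1 bound to the chiral boronate should deliver CH2 from bis(iodomethyl)zinc to one alkene face, the E geometry passing stereospecifically into the trans ring and the (4R,5R) ligand setting both ring centres as (1S,2S).

Step 2
Reactants: 2 [(1S,2S)-2-butylcyclopropyl]methanol
Product: 3 [(1S,2S)-2-butylcyclopropyl]methyl 4-methylbenzenesulfonate
Conditions: TsCl, Et3N, DMAP (cat.), CH2Cl2, 0 °C; used at once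
Reagents that add atoms: 4-methylbenzenesulfonyl chloride, Cc1ccc(cc1)S(Cl)(=O)=O
Why: O-sulfonylation of a primary alcohol touches no ring bond and no stereocentre, and the cold, immediate use should keep the ionisation-prone cyclopropylcarbinyl sulfonate intact.

Step 3
Reactants: 3 [(1S,2S)-2-butylcyclopropyl]methyl 4-methylbenzenesulfonate
Product: 4 (1S,2S)-1-(but-3-en-1-yl)-2-butylcyclopropane
Conditions: allylmagnesium bromide (2 equiv), CuI (10 mol%), THF, −40 °C to 0 °C
Reagents that add atoms: allylmagnesium bromide, C=CC[Mg]Br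
Why: Copper-catalysed Grignard–sulfonate coupling (Kochi type) is a direct SN2 displacement at the primary carbon without a free cyclopropylcarbinyl radical or cation, so the three-membered ring and its two centres should survive.

Step 4
Reactants: 5 but-3-yn-1-ol
Product: 6 but-3-yn-1-yl N,N-di(propan-2-yl)carbamate
Conditions: N,N-diisopropylcarbamoyl chloride, Et3N, CH2Cl2, reflux
Reagents that add atoms: N,N-diisopropylcarbamoyl chloride, CC(C)N(C(C)C)C(Cl)=O
Why: Acyl substitution at the carbamoyl chloride (O-carbamoylation) installs the group that later directs lithiation.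

Step 5
Reactants: 6 but-3-yn-1-yl N,N-di(propan-2-yl)carbamate
Product: 8 (3E)-4-iodobut-3-en-1-yl N,N-di(propan-2-yl)carbamate, via alkenylzirconocene chloride 7 (not isolated)
Conditions: Cp2Zr(H)Cl (1.3 equiv), THF, rt; then I2, 0 °C
Reagents that add atoms: iodine, II
Why: Schwartz hydrozirconation adds Zr–H syn across the terminal alkyne with zirconium at the terminus, and iodinolysis with retention should give the E-iodoalkene only; the hindered carbamate should not be reduced.

Step 6
Reactants: 4 (1S,2S)-1-(but-3-en-1-yl)-2-butylcyclopropane and 8 (3E)-4-iodobut-3-en-1-yl N,N-di(propan-2-yl)carbamate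
Product: 10 (3E)-8-[(1S,2S)-2-butylcyclopropyl]oct-3-en-1-yl N,N-di(propan-2-yl)carbamate, via alkylborane 9 (not isolated)
Conditions: 9-BBN (0.5 M in THF), rt; then 8, PdCl2(dppf) (5 mol%), 3 M aq. NaOH, THF, 60 °C
Reagents that add atoms: none
Why: Anti-Markovnikov hydroboration of the terminal alkene followed by B-alkyl Suzuki–Miyaura coupling, which proceeds with retention at the alkenyl iodide, should give the E C6=C7 alkene with four methylenes between it and the ring.

Step 7
Reactants: 10 (3E)-8-[(1S,2S)-2-butylcyclopropyl]oct-3-en-1-yl N,N-di(propan-2-yl)carbamate and 11 tert-butyl (4S)-4-formyl-2,2-dimethyl-1,3-oxazolidine-3-carboxylate (Garner's aldehyde)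
Product: 13 tert-butyl (4S)-4-[(1S,2R,4E)-9-[(1S,2S)-2-butylcyclopropyl]-2-{[di(propan-2-yl)carbamoyl]oxy}-1-hydroxynon-4-en-1-yl]-2,2-dimethyl-1,3-oxazolidine-3-carboxylate, via lithiated carbamate 12 (not isolated)
Conditions: (−)-sparteine (1.3 equiv), s-BuLi (1.25 equiv), Et2O, −78 °C, 5 h; then 11 (1.5 equiv), −78 °C; MeOH/AcOH quench at −78 °C
Reagents that add atoms: none
Why: s-BuLi held by (−)-sparteine and precomplexed to the carbamate carbonyl removes the pro-S hydrogen of the OCH2 group (future C4) in preference to the allylic C5–H, and the dipole-stabilised, configurationally stable (S)-α-lithio carbamate 12 then attacks the formyl carbon of 11 (future C3) with retention at carbon, which makes the C3–C4 bond and joins the two halves. The closest known reaction type is Hoppe's sparteine-mediated asymmetric lithiation–substitution of O-alkyl carbamates with carbonyl electrophiles. No ring is closed. C4 (R) is set by the reagent, since the diamine selects the pro-S proton and the electrophile enters with retention; C3 (S) is set by the C2 centre of 11 through Felkin–Anh attack anti to the N-Boc nitrogen, which should favour the 2,3-anti adduct; C2 comes unchanged from L-serine. The step needs α-oxy over allylic deprotonation, secured by the directing carbamate, and one aldehyde face, secured by the bulky non-chelating lithium–diamine reagent at −78 °C, which also suppresses epimerisation of 11. The minor C3 epimer should be removable by chromatography, and any 3-O-carbamate from a 1,2-carbamoyl shift converges in step 9.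

Step 8
Reactants: 13 tert-butyl (4S)-4-[(1S,2R,4E)-9-[(1S,2S)-2-butylcyclopropyl]-2-{[di(propan-2-yl)carbamoyl]oxy}-1-hydroxynon-4-en-1-yl]-2,2-dimethyl-1,3-oxazolidine-3-carboxylate
Product: 14 (2S,3S,4R,6E)-2-amino-11-[(1S,2S)-2-butylcyclopropyl]-1,3-dihydroxyundec-6-en-4-yl N,N-di(propan-2-yl)carbamate
Conditions: 3 M aq. HCl, MeOH, 40 °C; then aq. NaOH to pH 11
Reagents that add atoms: none
Why: Acid hydrolysis of the N,O-isopropylidene aminal and acidolysis of the Boc group free N2 and O1 without touching a stereocentre, while the hindered dialkylcarbamate, the isolated alkene and the alkylcyclopropane should be stable to dilute acid.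

Step 9
Reactants: 14 (2S,3S,4R,6E)-2-amino-11-[(1S,2S)-2-butylcyclopropyl]-1,3-dihydroxyundec-6-en-4-yl N,N-di(propan-2-yl)carbamate
Product: 15 (2S,3S,4R,6E)-2-amino-11-[(1S,2S)-2-butylcyclopropyl]undec-6-ene-1,3,4-triol
Conditions: LiAlH4 (8 equiv), THF, reflux; then H2O, 15% aq. NaOH, H2O
Reagents that add atoms: none
Why: Hydride reduction of the carbamate cleaves the acyl C–O bond and releases the C4 hydroxyl with retention, the isolated alkene and cyclopropane being inert; it is placed after Boc removal because LiAlH4 would turn an N-Boc group into N-methyl.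

Step 10
Reactants: 16 1-bromodocosane and 17 methyl (2R)-oxirane-2-carboxylate
Product: 19 methyl (2R)-2-hydroxypentacosanoate, via docosylmagnesium bromide 18 (not isolated)
Conditions: Mg, THF, 50 °C; then CuI (10 mol%), 17, THF, −40 °C; aq. NH4Cl
Reagents that add atoms: none
Why: Copper-catalysed SN2 opening of the glycidate by the Grignard reagent at the unsubstituted CH2 should outrun addition to the ester at low temperature, and the oxygen-bearing centre is not involved, so (R) is kept.

Step 11
Reactants: 19 methyl (2R)-2-hydroxypentacosanoate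
Product: 20 (2R)-2-hydroxypentacosanoic acid
Conditions: LiOH·H2O, THF/MeOH/H2O, 50 °C; then 1 M HCl
Reagents that add atoms: lithium hydroxide, [Li+].[OH-]
Why: Ester saponification by acyl–oxygen cleavage leaves the α-hydroxy centre untouched.

Step 12
Reactants: 15 (2S,3S,4R,6E)-2-amino-11-[(1S,2S)-2-butylcyclopropyl]undec-6-ene-1,3,4-triol and 20 (2R)-2-hydroxypentacosanoic acid
Product: 21 (2R)-N-[(2S,3S,4R,6E)-11-[(1S,2S)-2-butylcyclopropyl]-1,3,4-trihydroxyundec-6-en-2-yl]-2-hydroxypentacosanamide
Conditions: EDC·HCl, HOBt, Et3N, THF/CH2Cl2, 40 °C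
Reagents that add atoms: none
Why: Carbodiimide/HOBt amide coupling through the benzotriazolyl active ester should acylate the amine selectively over the four hydroxyl groups and leaves all stereocentres untouched.

Compound list
1 | (2E)-hept-2-en-1-ol | CCCC/C=C/CO | starting material
2 | [(1S,2S)-2-butylcyclopropyl]methanol | OC[C@H]1C[C@@H]1CCCC | intermediate
3 | [(1S,2S)-2-butylcyclopropyl]methyl 4-methylbenzenesulfonate | Cc1ccc(cc1)S(=O)(=O)OC[C@H]2C[C@@H]2CCCC | intermediate
4 | (1S,2S)-1-(but-3-en-1-yl)-2-butylcyclopropane | C=CCC[C@H]1C[C@@H]1CCCC | intermediate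
5 | but-3-yn-1-ol | C#CCCO | starting material
6 | but-3-yn-1-yl N,N-di(propan-2-yl)carbamate | C#CCCOC(=O)N(C(C)C)C(C)C | intermediate
7 | chlorobis(cyclopentadienyl)[(1E)-4-{[di(propan-2-yl)carbamoyl]oxy}but-1-en-1-yl]zirconium (formed in the flask; cyclopentadienyl rings drawn σ-bonded) | CC(C)N(C(C)C)C(=O)OCC/C=C/[Zr](Cl)(C1C=CC=C1)C1C=CC=C1 | intermediate
8 | (3E)-4-iodobut-3-en-1-yl N,N-di(propan-2-yl)carbamate | CC(C)N(C(C)C)C(=O)OCC/C=C/I | intermediate
9 | 9-{4-[(1S,2S)-2-butylcyclopropyl]butyl}-9-borabicyclo[3.3.1]nonane (formed in the flask) | C1CC2CCCC(C1)B2CCCC[C@H]3C[C@@H]3CCCC | intermediate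
10 | (3E)-8-[(1S,2S)-2-butylcyclopropyl]oct-3-en-1-yl N,N-di(propan-2-yl)carbamate | CC(C)N(C(C)C)C(=O)OCC/C=C/CCCC[C@H]1C[C@@H]1CCCC | intermediate
11 | tert-butyl (4S)-4-formyl-2,2-dimethyl-1,3-oxazolidine-3-carboxylate | O=C[C@@H]1COC(C)(C)N1C(=O)OC(C)(C)C | starting material
12 | (1S,3E)-8-[(1S,2S)-2-butylcyclopropyl]-1-lithiooct-3-en-1-yl N,N-di(propan-2-yl)carbamate as its (−)-sparteine complex (formed in the flask; diamine ligand not drawn) | [Li][C@H](OC(=O)N(C(C)C)C(C)C)C/C=C/CCCC[C@H]1C[C@@H]1CCCC | intermediate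
13 | tert-butyl (4S)-4-[(1S,2R,4E)-9-[(1S,2S)-2-butylcyclopropyl]-2-{[di(propan-2-yl)carbamoyl]oxy}-1-hydroxynon-4-en-1-yl]-2,2-dimethyl-1,3-oxazolidine-3-carboxylate | CC(C)(C)OC(=O)N1[C@@H](COC1(C)C)[C@H](O)[C@H](OC(=O)N(C(C)C)C(C)C)C/C=C/CCCC[C@H]2C[C@@H]2CCCC | intermediate
14 | (2S,3S,4R,6E)-2-amino-11-[(1S,2S)-2-butylcyclopropyl]-1,3-dihydroxyundec-6-en-4-yl N,N-di(propan-2-yl)carbamate | N[C@@H](CO)[C@H](O)[C@H](OC(=O)N(C(C)C)C(C)C)C/C=C/CCCC[C@H]1C[C@@H]1CCCC | intermediate
15 | (2S,3S,4R,6E)-2-amino-11-[(1S,2S)-2-butylcyclopropyl]undec-6-ene-1,3,4-triol | N[C@@H](CO)[C@H](O)[C@H](O)C/C=C/CCCC[C@H]1C[C@@H]1CCCC | intermediate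
16 | 1-bromodocosane | CCCCCCCCCCCCCCCCCCCCCCBr | starting material
17 | methyl (2R)-oxirane-2-carboxylate | COC(=O)[C@H]1CO1 | starting material
18 | docosylmagnesium bromide (formed in the flask) | CCCCCCCCCCCCCCCCCCCCCC[Mg]Br | intermediate
19 | methyl (2R)-2-hydroxypentacosanoate | CCCCCCCCCCCCCCCCCCCCCCC[C@@H](O)C(=O)OC | intermediate
20 | (2R)-2-hydroxypentacosanoic acid | CCCCCCCCCCCCCCCCCCCCCCC[C@@H](O)C(=O)O | intermediate
21 | (2R)-N-[(2S,3S,4R,6E)-11-[(1S,2S)-2-butylcyclopropyl]-1,3,4-trihydroxyundec-6-en-2-yl]-2-hydroxypentacosanamide | CCCCCCCCCCCCCCCCCCCCCCC[C@@H](O)C(=O)N[C@@H](CO)[C@H](O)[C@H](O)C/C=C/CCCC[C@H]1C[C@@H]1CCCC | target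

Total step count: 12. Longest linear sequence: 8 steps (1, 2, 3, 6, 7, 8, 9, 12).

Steps most likely to fail

Step 7. The risk is poor facial selectivity in the attack on the aldehyde, since the lithiated carbamate itself exerts little simple diastereocontrol, so that much C3 epimer forms. The fallback sets out from 13 taken as its C3-epimer mixture. Buffered Dess–Martin oxidation should give the ketone tert-butyl (4S)-4-{(2R,4E)-9-[(1S,2S)-2-butylcyclopropyl]-2-{[di(propan-2-yl)carbamoyl]oxy}non-4-enoyl}-2,2-dimethyl-1,3-oxazolidine-3-carboxylate F1. Reduction with Zn(BH4)2 in Et2O at −30 °C is chelation-controlled: zinc bridges the ketone oxygen and a flanking carbamate carbonyl, and either chelate should lead hydride to the same face. This should converge both epimers on the (1S)-alcohol and return the route to 13.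

Step 9. The risk is incomplete reductive cleavage of the hindered carbamate, or transfer of the carbamoyl group to the free amine under the basic conditions. The fallback sets out from 10 and changes the α-oxy carbanion to Still's type.
- The lithiated species of step 7 is quenched with Bu3SnCl (retention) to give (1S,3E)-8-[(1S,2S)-2-butylcyclopropyl]-1-(tributylstannyl)oct-3-en-1-yl N,N-di(propan-2-yl)carbamate F2.
- DIBAL-H in THF at 0 °C removes the carbamate before any nitrogen is present and gives (1S,3E)-8-[(1S,2S)-2-butylcyclopropyl]-1-(tributylstannyl)oct-3-en-1-ol F3.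
- MOMCl/iPr2NEt gives tributyl[(1S,3E)-8-[(1S,2S)-2-butylcyclopropyl]-1-(methoxymethoxy)oct-3-en-1-yl]stannane F4.
- Tin–lithium exchange with n-BuLi in THF at −78 °C (retention) gives [(1S,3E)-8-[(1S,2S)-2-butylcyclopropyl]-1-(methoxymethoxy)oct-3-en-1-yl]lithium F5.
- Addition of F5 to 11 gives tert-butyl (4S)-4-[(1S,2R,4E)-9-[(1S,2S)-2-butylcyclopropyl]-1-hydroxy-2-(methoxymethoxy)non-4-en-1-yl]-2,2-dimethyl-1,3-oxazolidine-3-carboxylate F6.
- 3 M HCl in MeOH then removes the methoxymethyl, Boc and acetonide groups together, and the route is rejoined at 15.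

Step 3. The risk is ionisation of the cyclopropylcarbinyl tosylate before or during the coupling, with opening or expansion of the three-membered ring. The fallback sets out from 2 and avoids any leaving group on the carbon next to the ring.
- Dess–Martin oxidation gives (1S,2S)-2-butylcyclopropane-1-carbaldehyde F7.
- Horner–Wadsworth–Emmons reaction with triethyl phosphonoacetate/NaH gives ethyl (2E)-3-[(1S,2S)-2-butylcyclopropyl]prop-2-enoate F8.
- Hydride conjugate reduction with [(Ph3P)CuH]6, which involves no radical next to the ring, gives ethyl 3-[(1S,2S)-2-butylcyclopropyl]propanoate F9.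
- DIBAL-H at −78 °C gives 3-[(1S,2S)-2-butylcyclopropyl]propanal F10.
- Wittig methylenation with Ph3P=CH2 returns the route to 4.

Further compounds
F1 | step 7 | tert-butyl (4S)-4-{(2R,4E)-9-[(1S,2S)-2-butylcyclopropyl]-2-{[di(propan-2-yl)carbamoyl]oxy}non-4-enoyl}-2,2-dimethyl-1,3-oxazolidine-3-carboxylate | CC(C)(C)OC(=O)N1[C@@H](COC1(C)C)C(=O)[C@H](OC(=O)N(C(C)C)C(C)C)C/C=C/CCCC[C@H]2C[C@@H]2CCCC
F2 | step 9 | (1S,3E)-8-[(1S,2S)-2-butylcyclopropyl]-1-(tributylstannyl)oct-3-en-1-yl N,N-di(propan-2-yl)carbamate | CCCC[Sn](CCCC)(CCCC)[C@H](OC(=O)N(C(C)C)C(C)C)C/C=C/CCCC[C@H]1C[C@@H]1CCCC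
F3 | step 9 | (1S,3E)-8-[(1S,2S)-2-butylcyclopropyl]-1-(tributylstannyl)oct-3-en-1-ol | CCCC[Sn](CCCC)(CCCC)[C@H](O)C/C=C/CCCC[C@H]1C[C@@H]1CCCC
F4 | step 9 | tributyl[(1S,3E)-8-[(1S,2S)-2-butylcyclopropyl]-1-(methoxymethoxy)oct-3-en-1-yl]stannane | CCCC[Sn](CCCC)(CCCC)[C@H](OCOC)C/C=C/CCCC[C@H]1C[C@@H]1CCCC
F5 | step 9 | [(1S,3E)-8-[(1S,2S)-2-butylcyclopropyl]-1-(methoxymethoxy)oct-3-en-1-yl]lithium | [Li][C@H](OCOC)C/C=C/CCCC[C@H]1C[C@@H]1CCCC
F6 | step 9 | tert-butyl (4S)-4-[(1S,2R,4E)-9-[(1S,2S)-2-butylcyclopropyl]-1-hydroxy-2-(methoxymethoxy)non-4-en-1-yl]-2,2-dimethyl-1,3-oxazolidine-3-carboxylate | CC(C)(C)OC(=O)N1[C@@H](COC1(C)C)[C@H](O)[C@H](OCOC)C/C=C/CCCC[C@H]2C[C@@H]2CCCC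
F7 | step 3 | (1S,2S)-2-butylcyclopropane-1-carbaldehyde | O=C[C@H]1C[C@@H]1CCCC
F8 | step 3 | ethyl (2E)-3-[(1S,2S)-2-butylcyclopropyl]prop-2-enoate | CCOC(=O)/C=C/[C@H]1C[C@@H]1CCCC
F9 | step 3 | ethyl 3-[(1S,2S)-2-butylcyclopropyl]propanoate | CCOC(=O)CC[C@H]1C[C@@H]1CCCC
F10 | step 3 | 3-[(1S,2S)-2-butylcyclopropyl]propanal | O=CCC[C@H]1C[C@@H]1CCCC
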